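The vessel is closed and holds a racemate, and before charging it I must decide what to change: cleaner material, a longer time, or more reagent.

| flask | left-handed substrate | right-handed substrate | reagent | free catalyst | impurity | remark | time |
|---|---|---|---|---|---|---|---|
| alder | 0.043 M | 0.043 M | 0.051 M | 7.1 mM | 1.7 mM | run made earlier |  |
| maple | 0.064 M | 0.064 M | 0.051 M | 7.1 mM | 1.7 mM | run made earlier |  |
| cedar | 0.085 M | 0.085 M | 0.051 M | 7.1 mM | 2.5 mM | run made earlier |  |
| flask | 0.085 M | 0.085 M | 0.0510 M | 7.1 mM | 1.7 mM |  | 80 min |

| run | time / min | left-handed substrate / % | right-handed substrate / % | left-handed product / % |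
|---|---|---|---|---|
| alder | 6.00 | 36.7 | 43.5 | 14.0 |
| alder | 15.0 | 29.0 | 38.4 | 21.6 |
| alder | 20.0 | 25.1 | 36.3 | 24.6 |
| alder | 30.0 | 20.9 | 34.1 | 29.3 |
| alder | 40.0 | 19.7 | 33.1 | 30.9 |
| alder | 50.0 | 17.6 | 31.8 | 33.1 |
| maple | 6.00 | 36.9 | 44.1 | 12.6 |
| maple | 15.0 | 30.3 | 41.7 | 19.9 |
| maple | 20.0 | 28.1 | 39.7 | 21.3 |
| maple | 30.0 | 26.2 | 38.0 | 23.3 |
| maple | 40.0 | 25.1 | 37.1 | 23.3 |
| maple | 50.0 | 24.6 | 37.5 | 25.2 |
| cedar | 10.0 | 36.3 | 43.8 | 13.6 |
| cedar | 20.0 | 32.9 | 41.9 | 17.0 |
| cedar | 30.0 | 31.6 | 41.0 | 18.4 |
| cedar | 40.0 | 30.7 | 40.6 | 18.9 |
| cedar | 50.0 | 29.6 | 40.5 | 20.0 |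

(each reading ± 0.5 percentage points)

- free catalyst is single-handed; left-handed substrate and right-handed substrate are mirror images of each other, charged as a racemate, each of them at the stated concentration
- an excess is the difference of the two amounts in percent of their sum
- an excess is below zero if the other one leads

1. part of the left-handed substrate and right-handed substrate charged together that has reacted at 80 min
2. excess of left-handed product over right-handed product in the product at 80 min
3. excess of right-handed substrate over left-handed substrate among what is left of the two at 80 min

I reckon in fractions of the charge. My quantity is the reagent ceiling: the reagent charged over the two substrates charged together, 30.0 % for this flask. It is the most that can react if each substrate takes one reagent, the reagent being the limiting reagent.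

The readings test it. At 50.0 min alder has reacted 50.6 % against a ceiling of 59.3 %, and maple 37.9 % against 39.8 %. Cedar, at 50.0 min, has reacted 29.9 % against 30.0 %.

Cedar has the substrates and reagent of this flask, but more impurity, and I read the approach to the ceiling from it. Its gap to the ceiling is 4.8 percentage points at 20.0 min and 1.3 points at 40.0 min, so the gap halves in about 10.6 min. Carried to 80 min, that halving gives me an estimated gap of 0.095 points, against a scatter of 0.5 points.

So I expect 29.9 % reacted. Cedar's last readings give me an eS of 15.5 % and, with the right-handed product by difference, an eP of 33.8 %. I keep time and impurity as they stand. If I want more reacted, I change the reagent.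

The forecast, close to mine but not equal, says 29.8 %, 35.5 % and 15.1 %, expecting the flask to have “essentially used up the reagent”.

The flask gives 30.0 %, 34.6 % and 14.8 %.

    reagent + free catalyst + right-handed substrate → free catalyst + right-handed product (k = 2.24 M⁻² s⁻¹)
    reagent + free catalyst + left-handed substrate → free catalyst + left-handed product (k = 5.31 M⁻² s⁻¹)
    free catalyst ⇌ dormant form (K = 0.740, k = 0.00225 s⁻¹)
    free catalyst + impurity → spent catalyst (k = 1230 M⁻¹ s⁻¹)

At 80.0 min the flask's reagent stands at 0.10 % of its charge, and the ceiling times the reagent used is 30.0 %. In this flask, leaving out the passing of free catalyst and impurity into spent catalyst makes no difference to the part reacted. A second flask, like this one but charged with 0.13 M of reagent, has a ceiling of 76.5 %. At 80 min that second flask has reacted 73.5 %, with 3.9 % of its reagent left, and its ceiling times the reagent used is 73.5 %.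

All runs were generated by integration with made-up constants; scatter was added.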